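## Retrosynthetic overview

1. The target is an ent-labdane (C5, C9 and C10 are opposite to sclareolide), so ring A is bought and ring B is built last; the endgame is tert-butyl ester cleavage and C7=C8 dehydrogenation of an 8-methyl-6-ketone.
2. The (Z)-acetoxymethyl enoate comes from a Negishi coupling on a chelation-derived (Z)-enol triflate, made from a β-keto ester, made from a C13 acid.
3. Ring B (C9–C10, quaternary C10) and the C11–C12 bond form together in one light-driven radical addition/6-endo cyclisation of an acyclic dienone with bromoacetic acid.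
4. The dienone comes from 2,6,6-trimethylcyclohexenyllithium (Shapiro) and an (S)-3-methylpent-4-enoyl Weinreb amide, obtained from (R)-citronellic acid by dealkenylation.
5. The C8 methyl stereocentre of citronellic acid steers C9, C10 and C5 and is erased when C7=C8 is introduced.

Assumption: (R)-(+)-citronellic acid of ≥98% ee is the bought source of chirality, racemic 2,2,6-trimethylcyclohexanone is used (its stereocentre is lost in step 4), and labdane numbering C1–C20 is used in the comments.

## Route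

**Step 1**
Reactants: 1 (R)-(+)-citronellic acid
Product: 3 (3R)-N-methoxy-N,3,7-trimethyloct-6-enamide, via acyl imidazolide 2 (not isolated)
Conditions: CDI, CH2Cl2, 0 → 25 °C; then MeNHOMe·HCl, 25 °C
Reagents that add atoms: N,O-dimethylhydroxylamine hydrochloride, CNOC.Cl
Why: CDI turns the acid into its acyl imidazolide, which the hydroxylamine acylates (Weinreb amide formation); the C3 stereocentre is not involved.

**Step 2**
Reactants: 3 (3R)-N-methoxy-N,3,7-trimethyloct-6-enamide
Product: 5 (3S)-N-methoxy-N,3-dimethylpent-4-enamide, via methoxy hydroperoxide 4 (not isolated)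
Conditions: O3, CH2Cl2/MeOH, −78 °C; then FeSO4·7H2O, Cu(OAc)2·H2O, MeOH/H2O, 0 → 25 °C
Reagents that add atoms: none
Why: Criegee ozonolysis in methanol gives acetone and the α-methoxy hydroperoxide at the less substituted carbon; divalent iron reduces it to an alkoxy radical that loses methyl formate by β-scission, and divalent copper oxidises the primary radical to the terminal alkene (Schreiber-type dealkenylation); C3 is untouched and is called S only because vinyl now outranks CH2C(O).

**Step 3**
Reactants: 6 2,2,6-trimethylcyclohexanone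
Product: 7 N'-(2,2,6-trimethylcyclohexylidene)-2,4,6-tri(propan-2-yl)benzenesulfonohydrazide
Conditions: 2,4,6-(iPr)3C6H2SO2NHNH2, HCl (cat.), MeCN, 25 °C
Reagents that add atoms: 2,4,6-triisopropylbenzenesulfonohydrazide, CC(C)c1cc(C(C)C)c(S(=O)(=O)NN)c(C(C)C)c1
Why: Acid-catalysed condensation gives the arenesulfonylhydrazone needed for a Shapiro reaction; its only α-hydrogen is at C6.

**Step 4**
Reactants: 7 N'-(2,2,6-trimethylcyclohexylidene)-2,4,6-tri(propan-2-yl)benzenesulfonohydrazide; 5 (3S)-N-methoxy-N,3-dimethylpent-4-enamide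
Product: 9 (3S)-3-methyl-1-(2,6,6-trimethylcyclohex-1-en-1-yl)pent-4-en-1-one, via vinyllithium 8 (not isolated)
Conditions: n-BuLi (2.2 equiv), TMEDA, THF/hexane, −78 → 0 °C; then 5, −78 → 25 °C; aq. NH4Cl
Reagents that add atoms: none
Why: The Shapiro reaction (double deprotonation, loss of sulfinate and N2) gives the tetrasubstituted vinyllithium, which adds once to the Weinreb amide because the chelated tetrahedral adduct survives until work-up; the racemic centre of 6 becomes sp2 and the C8 centre from 5 is untouched.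

**Step 5**
Reactants: 9 (3S)-3-methyl-1-(2,6,6-trimethylcyclohex-1-en-1-yl)pent-4-en-1-one; 10 bromoacetic acid
Product: 11 3-[(1R,2S,4aR,8aS)-2,5,5,8a-tetramethyl-4-oxodecahydronaphthalen-1-yl]propanoic acid
Conditions: 10 (2 equiv), (Me3Si)3SiH (1.5 equiv, syringe pump), [Ir(dF(CF3)ppy)2(dtbbpy)]PF6 (1 mol%), LiBr (10 mol%), MeCN, 450 nm LEDs, 25 °C
Reagents that add atoms: none
Why: Proposed new method: a light-driven three-component radical cascade in which a photocatalytically generated silyl radical abstracts bromine from 10, the electrophilic carboxymethyl radical adds to the terminal vinyl carbon of 9 (C11–C12), the nucleophilic secondary C9 radical closes ring B by polarity-matched 6-endo-trig attack on the β-carbon C10 of the ring A enone (5-exo would hit the α-carbon), and the tertiary α-keto radical at C5 takes hydrogen from the silane anti to the new angular methyl (trans fusion, also the thermodynamic epimer); in the chair transition state C20 is forced axial, so the bought C8 methyl stays equatorial to avoid a 1,3-diaxial Me/Me clash and thereby selects the face of C10 (10S), while the C9 chain sits equatorial next to the small C8–H (9R); any C9 bromide from atom transfer is reopened by the silyl radical, and slow silane addition limits premature reduction; closest known chemistry is silane- or stannane-mediated addition/cyclisation annulations of α-halo carbonyl compounds with alkenes and 6-endo cyclisations of alkyl radicals onto enones whose carbonyl lies in the new ring, not yet shown on a twisted, fully substituted 1-acylcyclohexene under remote methyl control.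

**Step 6**
Reactants: 11 3-[(1R,2S,4aR,8aS)-2,5,5,8a-tetramethyl-4-oxodecahydronaphthalen-1-yl]propanoic acid; 12 mono-tert-butyl malonate
Product: 15 tert-butyl 3-oxo-5-[(1R,2S,4aR,8aS)-2,5,5,8a-tetramethyl-4-oxodecahydronaphthalen-1-yl]pentanoate, via acyl imidazolide 13 (not isolated), via acylmalonate 14 (not isolated)
Conditions: CDI, THF, 25 °C; then 12, MgCl2, Et3N, MeCN, 25 °C; 1 M HCl
Reagents that add atoms: none
Why: Masamune–Brooks homologation: the acyl imidazolide C-acylates the magnesium enolate of the malonate half-ester and the acylmalonate loses CO2 on acidification; the soft enolate leaves the hindered C6 ketone alone, and Et3N equilibrates any cis-fused C5 epimer to the trans-decalin.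

**Step 7**
Reactants: 15 tert-butyl 3-oxo-5-[(1R,2S,4aR,8aS)-2,5,5,8a-tetramethyl-4-oxodecahydronaphthalen-1-yl]pentanoate
Product: 16 tert-butyl (2Z)-5-[(1R,2S,4aR,8aS)-2,5,5,8a-tetramethyl-4-oxodecahydronaphthalen-1-yl]-3-{[(trifluoromethyl)sulfonyl]oxy}pent-2-enoate
Conditions: Tf2O, sat. aq. LiOH, PhMe, 5 °C
Reagents that add atoms: trifluoromethanesulfonic anhydride, O=S(=O)(OS(=O)(=O)C(F)(F)F)C(F)(F)F
Why: O-Triflation of the chelated lithium enolate of the β-keto ester places OTf cis to the ester (Z), the position C16 must take.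

**Step 8**
Reactants: 16 tert-butyl (2Z)-5-[(1R,2S,4aR,8aS)-2,5,5,8a-tetramethyl-4-oxodecahydronaphthalen-1-yl]-3-{[(trifluoromethyl)sulfonyl]oxy}pent-2-enoate; 17 bromomethyl acetate
Product: 19 tert-butyl (2Z)-3-(acetoxymethyl)-5-[(1R,2S,4aR,8aS)-2,5,5,8a-tetramethyl-4-oxodecahydronaphthalen-1-yl]pent-2-enoate, via acetoxymethylzinc bromide 18 (not isolated)
Conditions: 17, Zn dust, LiCl, THF, 25 °C; then 16, Pd(OAc)2 (2 mol%), SPhos (4 mol%), THF, 25 °C
Reagents that add atoms: none
Why: Zinc insertion gives the acyloxymethylzinc reagent and Negishi coupling replaces OTf with retention, so CH2OAc ends cis to the ester and the C12 chain trans; room temperature and a bulky phosphine keep the product allylic acetate from ionising on zerovalent palladium.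

**Step 9**
Reactants: 19 tert-butyl (2Z)-3-(acetoxymethyl)-5-[(1R,2S,4aR,8aS)-2,5,5,8a-tetramethyl-4-oxodecahydronaphthalen-1-yl]pent-2-enoate
Product: 20 tert-butyl (2Z)-3-(acetoxymethyl)-5-[(1R,4aR,8aS)-2,5,5,8a-tetramethyl-4-oxo-1,4,4a,5,6,7,8,8a-octahydronaphthalen-1-yl]pent-2-enoate
Conditions: IBX (2 equiv), DMSO/PhF, 70 °C
Reagents that add atoms: none
Why: IBX dehydrogenation of the ketone through its enol can only give C7=C8 because C5 is flanked by the quaternary carbons C4 and C10; this erases the C8 controller centre and leaves C5, C9 and C10 untouched under non-basic conditions.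

**Step 10**
Reactants: 20 tert-butyl (2Z)-3-(acetoxymethyl)-5-[(1R,4aR,8aS)-2,5,5,8a-tetramethyl-4-oxo-1,4,4a,5,6,7,8,8a-octahydronaphthalen-1-yl]pent-2-enoate
Product: 21 (2Z)-3-(acetoxymethyl)-5-[(1R,4aR,8aS)-2,5,5,8a-tetramethyl-4-oxo-1,4,4a,5,6,7,8,8a-octahydronaphthalen-1-yl]pent-2-enoic acid (CNP0145331.2)
Conditions: CF3CO2H/CH2Cl2 (1:4), 0 → 25 °C
Reagents that add atoms: none
Why: Acidolysis (E1 loss of the tert-butyl cation as isobutene) frees the acid without touching the primary allylic acetate, the enone or the γ-stereocentre C9.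

## Compound list

1 | (R)-(+)-citronellic acid, (3R)-3,7-dimethyloct-6-enoic acid | C[C@H](CCC=C(C)C)CC(=O)O | starting material
2 | (3R)-1-(1H-imidazol-1-yl)-3,7-dimethyloct-6-en-1-one | C[C@H](CCC=C(C)C)CC(=O)n1ccnc1 | intermediate (not isolated)
3 | (3R)-N-methoxy-N,3,7-trimethyloct-6-enamide | C[C@H](CCC=C(C)C)CC(=O)N(C)OC | intermediate
4 | (3R)-6-hydroperoxy-N,6-dimethoxy-N,3-dimethylhexanamide (both C6 epimers) | C[C@H](CCC(OC)OO)CC(=O)N(C)OC | intermediate (not isolated)
5 | (3S)-N-methoxy-N,3-dimethylpent-4-enamide | C[C@H](C=C)CC(=O)N(C)OC | intermediate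
6 | 2,2,6-trimethylcyclohexanone (racemic) | CC1CCCC(C)(C)C1=O | starting material
7 | N'-(2,2,6-trimethylcyclohexylidene)-2,4,6-tri(propan-2-yl)benzenesulfonohydrazide (racemic) | CC1CCCC(C)(C)C1=NNS(=O)(=O)c1c(C(C)C)cc(C(C)C)cc1C(C)C | intermediate
8 | (2,6,6-trimethylcyclohex-1-en-1-yl)lithium | [Li]C1=C(C)CCCC1(C)C | intermediate (not isolated)
9 | (3S)-3-methyl-1-(2,6,6-trimethylcyclohex-1-en-1-yl)pent-4-en-1-one | C[C@H](C=C)CC(=O)C1=C(C)CCCC1(C)C | intermediate
10 | bromoacetic acid | OC(=O)CBr | starting material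
11 | 3-[(1R,2S,4aR,8aS)-2,5,5,8a-tetramethyl-4-oxodecahydronaphthalen-1-yl]propanoic acid | OC(=O)CC[C@@H]1[C@@H](C)CC(=O)[C@@H]2C(C)(C)CCC[C@@]12C | intermediate
12 | mono-tert-butyl malonate, 3-(tert-butoxy)-3-oxopropanoic acid | CC(C)(C)OC(=O)CC(=O)O | starting material
13 | 1-(1H-imidazol-1-yl)-3-[(1R,2S,4aR,8aS)-2,5,5,8a-tetramethyl-4-oxodecahydronaphthalen-1-yl]propan-1-one | O=C(CC[C@@H]1[C@@H](C)CC(=O)[C@@H]2C(C)(C)CCC[C@@]12C)n1ccnc1 | intermediate (not isolated)
14 | 2-(tert-butoxycarbonyl)-3-oxo-5-[(1R,2S,4aR,8aS)-2,5,5,8a-tetramethyl-4-oxodecahydronaphthalen-1-yl]pentanoic acid (magnesium salt, both C2 epimers) | CC(C)(C)OC(=O)C(C(=O)O)C(=O)CC[C@@H]1[C@@H](C)CC(=O)[C@@H]2C(C)(C)CCC[C@@]12C | intermediate (not isolated)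
15 | tert-butyl 3-oxo-5-[(1R,2S,4aR,8aS)-2,5,5,8a-tetramethyl-4-oxodecahydronaphthalen-1-yl]pentanoate | CC(C)(C)OC(=O)CC(=O)CC[C@@H]1[C@@H](C)CC(=O)[C@@H]2C(C)(C)CCC[C@@]12C | intermediate
16 | tert-butyl (2Z)-5-[(1R,2S,4aR,8aS)-2,5,5,8a-tetramethyl-4-oxodecahydronaphthalen-1-yl]-3-{[(trifluoromethyl)sulfonyl]oxy}pent-2-enoate | FC(F)(F)S(=O)(=O)O/C(=C\C(=O)OC(C)(C)C)CC[C@@H]1[C@@H](C)CC(=O)[C@@H]2C(C)(C)CCC[C@@]12C | intermediate
17 | bromomethyl acetate | CC(=O)OCBr | starting material
18 | (acetoxymethyl)zinc bromide | CC(=O)OC[Zn]Br | intermediate (not isolated)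
19 | tert-butyl (2Z)-3-(acetoxymethyl)-5-[(1R,2S,4aR,8aS)-2,5,5,8a-tetramethyl-4-oxodecahydronaphthalen-1-yl]pent-2-enoate | CC(=O)OC/C(=C\C(=O)OC(C)(C)C)CC[C@@H]1[C@@H](C)CC(=O)[C@@H]2C(C)(C)CCC[C@@]12C | intermediate
20 | tert-butyl (2Z)-3-(acetoxymethyl)-5-[(1R,4aR,8aS)-2,5,5,8a-tetramethyl-4-oxo-1,4,4a,5,6,7,8,8a-octahydronaphthalen-1-yl]pent-2-enoate | CC(=O)OC/C(=C\C(=O)OC(C)(C)C)CC[C@@H]1C(C)=CC(=O)[C@@H]2C(C)(C)CCC[C@@]12C | intermediate
21 | (2Z)-3-(acetoxymethyl)-5-[(1R,4aR,8aS)-2,5,5,8a-tetramethyl-4-oxo-1,4,4a,5,6,7,8,8a-octahydronaphthalen-1-yl]pent-2-enoic acid (16-acetoxy-6-oxo-ent-labda-7,13-dien-15-oic acid) | CC(=O)OC/C(=C\C(=O)O)CC[C@@H]1C(C)=CC(=O)[C@@H]2C(C)(C)CCC[C@@]12C | target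

## Step count and risks

Total steps: 10. Longest linear sequence: 9 (1 → 3 → 5 → 9 → 11 → 15 → 16 → 19 → 20 → 21; steps 1, 2, 4–10).

**Step 5 (the proposed new cascade).** The C9 radical may be reduced before it cyclises, or may close 5-exo. The fallback closes ring B by known polar chemistry, setting out from 9 and returning at 11. Cross-metathesis of 9 with allyltrimethylsilane (second-generation Grubbs catalyst RuCl2(H2IMes)(PCy3)(=CHPh), CH2Cl2, 40 °C) gives the allylsilane (3S,4E)-3-methyl-6-(trimethylsilyl)-1-(2,6,6-trimethylcyclohex-1-en-1-yl)hex-4-en-1-one F2. EtAlCl2 (PhMe, −78 → 0 °C) then triggers an intramolecular Hosomi–Sakurai conjugate allylation, an established way to make angular-methyl quaternary carbons in decalins, through the same chair with the C8 methyl equatorial, giving the 9-vinyl ketone (3S,4R,4aS,8aR)-4-ethenyl-3,4a,8,8-tetramethyloctahydronaphthalen-1(2H)-one F3. Cross-metathesis of F3 with acrylic acid (second-generation Hoveyda–Grubbs catalyst RuCl2(H2IMes)(=CH-C6H4-2-OiPr), CH2Cl2, 40 °C) gives (2E)-3-[(1S,2S,4aR,8aS)-2,5,5,8a-tetramethyl-4-oxodecahydronaphthalen-1-yl]prop-2-enoic acid F4, and H2 over Pd/C (EtOAc, 25 °C) saturates the side-chain alkene to give 11.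

**Step 2 (one-pot dealkenylation).** The Criegee split may partly go the other way, and the iron/copper fragmentation can give lower yields on an acyclic trisubstituted alkene. The fallback sets out from 3 and returns at 5 in two known operations. Ozonolysis with reductive work-up (O3, CH2Cl2, −78 °C; Me2S) gives the aldehyde (3R)-N-methoxy-N,3-dimethyl-6-oxohexanamide F1. Rhodium-catalysed transfer dehydroformylation ([Rh(cod)(OMe)]2, Xantphos, 3-methoxybenzoic acid, norbornadiene as formyl acceptor, THF, 22 → 60 °C) then removes the formyl carbon and gives the terminal alkene 5.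

**Step 8 (acetoxymethyl transfer).** The α-acyloxymethylzinc reagent may transfer sluggishly, and the product allylic acetate can be ionised by zerovalent palladium. The fallback sets out from 16 and returns at 19, introducing the carbinol first and the acetate only after the palladium step. Stille coupling of 16 with (tributylstannyl)methanol (Pd(PPh3)4, LiCl, dioxane, 80 °C) gives tert-butyl (2Z)-3-(hydroxymethyl)-5-[(1R,2S,4aR,8aS)-2,5,5,8a-tetramethyl-4-oxodecahydronaphthalen-1-yl]pent-2-enoate F5, whose bulky ester slows lactonisation. Immediate acetylation (Ac2O, pyridine, DMAP, 0 °C) gives 19.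

## Further compounds

F1 | step 2 | (3R)-N-methoxy-N,3-dimethyl-6-oxohexanamide | C[C@H](CCC=O)CC(=O)N(C)OC
F2 | step 5 | (3S,4E)-3-methyl-6-(trimethylsilyl)-1-(2,6,6-trimethylcyclohex-1-en-1-yl)hex-4-en-1-one | C[C@H](/C=C/C[Si](C)(C)C)CC(=O)C1=C(C)CCCC1(C)C
F3 | step 5 | (3S,4R,4aS,8aR)-4-ethenyl-3,4a,8,8-tetramethyloctahydronaphthalen-1(2H)-one | C=C[C@@H]1[C@@H](C)CC(=O)[C@@H]2C(C)(C)CCC[C@@]12C
F4 | step 5 | (2E)-3-[(1S,2S,4aR,8aS)-2,5,5,8a-tetramethyl-4-oxodecahydronaphthalen-1-yl]prop-2-enoic acid | OC(=O)/C=C/[C@@H]1[C@@H](C)CC(=O)[C@@H]2C(C)(C)CCC[C@@]12C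
F5 | step 8 | tert-butyl (2Z)-3-(hydroxymethyl)-5-[(1R,2S,4aR,8aS)-2,5,5,8a-tetramethyl-4-oxodecahydronaphthalen-1-yl]pent-2-enoate | OC/C(=C\C(=O)OC(C)(C)C)CC[C@@H]1[C@@H](C)CC(=O)[C@@H]2C(C)(C)CCC[C@@]12C
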